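**Retrosynthetic overview**
1. Numbering: C1 = CH2OH carbon, C3 = lactone carbonyl, C4/C12/C13 = butenolide α/β/γ carbons, C4a–C11a = nine-membered ring, C14/C15 = side-chain carbinols. After removal of two silyl ethers, the butenolide is cut at C4=C12 and at O–C13 in one operation, giving α-phosphono δ-lactone 18 (C3 carbonyl tied to the C1 oxygen, six-membered ring fused to the carbocycle) and trans-epoxy aldehyde 24 (C12–C15).
2. Enabling feature: the butenolide ring oxygen on C13 and the free hydroxyl on C14 are vicinal and anti, the imprint of a trans epoxide opened at its allylic carbon with inversion. C4=C12 is an olefination retron on the carbon α to C3, and the C1 hydroxymethyl on C11a lies 1,5 to C3, so the acid can be stored as a δ-lactone that contracts to the γ-lactone.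
3. Nine-membered ring: ring-closing metathesis to Z-C8=C9 on a trans-4,5-disubstituted δ-lactone, then C11 ketone to exocyclic methylene and hydroxyl-directed epoxidation from the C7 alcohol.
4. Stereocentres: C7 from (S)-linalool, C4a by organocatalytic Mukaiyama–Michael addition, C11a by organocatalytic α-hydroxymethylation, C13/C14 from a Sharpless epoxide.
5. Ring order: δ-lactone (step 6), nine-membered carbocycle (step 9), oxirane (step 12), butenolide with loss of the δ-lactone (step 20).

Key step: step 20

Assumption: (S)-(+)-linalool of high enantiomeric purity, S-tert-butyl thioacetate and diphenyl phosphorochloridite are taken as purchasable.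

Step 1
Reactants: 1 (S)-(+)-linalool
Product: 2 (3S)-3,7-dimethyl-3-(triethylsilyloxy)octa-1,6-diene
Conditions: Et3SiOTf, 2,6-lutidine, CH2Cl2, −78 to 0 °C
Reagents that add atoms: triethylsilyl trifluoromethanesulfonate, CC[Si](CC)(CC)OS(=O)(=O)C(F)(F)F
Why: Silylation of the tertiary alcohol is needed so that the hydroxyl cannot add to the aldehyde and enal made next; the C7 stereocentre is that of the starting material.

Step 2
Reactants: 2 (3S)-3,7-dimethyl-3-(triethylsilyloxy)octa-1,6-diene
Product: 3 (4S)-4-methyl-4-(triethylsilyloxy)hex-5-enal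
Conditions: O3 (1 equiv, Sudan red end point), pyridine, CH2Cl2, −78 °C
Reagents that add atoms: ozone, [O-][O+]=O
Why: Chemoselective ozonolysis should cleave the electron-rich trisubstituted alkene much faster than the vinyl group on the hindered silyloxy carbon, with pyridine turning the carbonyl oxide directly into the aldehyde.

Step 3
Reactants: 3 (4S)-4-methyl-4-(triethylsilyloxy)hex-5-enal
Product: 4 (2E,6S)-6-methyl-6-(triethylsilyloxy)octa-2,7-dienal
Conditions: Ph3P=CHCHO, toluene, 80 °C
Reagents that add atoms: (triphenylphosphoranylidene)acetaldehyde, O=CC=P(c1ccccc1)(c1ccccc1)c1ccccc1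
Why: Wittig olefination with the stabilised formylmethylene ylide should give the E-enal and stop at one homologation because the enal is less electrophilic than the saturated aldehyde.

Step 4
Reactants: 5 S-tert-butyl thioacetate
Product: 6 1-(tert-butylsulfanyl)-1-(trimethylsilyloxy)ethene
Conditions: LiN(iPr)2, Me3SiCl, THF, −78 °C
Reagents that add atoms: chlorotrimethylsilane, C[Si](C)(C)Cl
Why: Kinetic enolisation of the thioester and O-silylation (silyl ketene acetal formation) give the nucleophile for the Mukaiyama–Michael step.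

Step 5
Reactants: 4 (2E,6S)-6-methyl-6-(triethylsilyloxy)octa-2,7-dienal and 6 1-(tert-butylsulfanyl)-1-(trimethylsilyloxy)ethene
Product: 7 S-tert-butyl (3S,6S)-6-methyl-3-(2-oxoethyl)-6-(triethylsilyloxy)oct-7-enethioate
Conditions: (2R,5R)-5-benzyl-2-tert-butyl-3-methylimidazolidin-4-one trichloroacetate (20 mol%), i-PrOH (2 equiv), CH2Cl2, −78 °C
Reagents that add atoms: none
Why: Organocatalytic Mukaiyama–Michael addition through the E-iminium ion of 4, one face of which is shielded by the benzyl group of the (2R,5R)-imidazolidinone, should deliver the ketene thioacetal 1,4 from the open face and set C4a (3S in 7) under catalyst control.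

Step 6
Reactants: 7 S-tert-butyl (3S,6S)-6-methyl-3-(2-oxoethyl)-6-(triethylsilyloxy)oct-7-enethioate
Product: 9 (3S,4R)-4-[(3S)-3-methyl-3-(triethylsilyloxy)pent-4-en-1-yl]-6-oxooxane-3-carbaldehyde (trans lactone aldehyde), via hydroxymethyl aldehyde 8 (not isolated)
Conditions: CH2O (37% aq.), (R)-α,α-diphenylprolinol trimethylsilyl ether (10 mol%), NaH2PO4/Na2HPO4 buffer (pH 7), toluene, rt; then AgOCOCF3, Na2HPO4, CH2Cl2, rt
Reagents that add atoms: formaldehyde, C=O
Why: Enamine-catalysed α-hydroxymethylation should set C11a under control of the (R)-diarylprolinol silyl ether (attack on the enamine face away from the diarylsilyloxymethyl group), and silver-assisted thioester activation then closes the δ-lactone (lactonisation) as the trans-4,5-disubstituted ring, which is also the preferred diequatorial isomer.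

Step 7
Reactants: 9 trans lactone aldehyde
Product: 10 (4R,5S)-5-(1-hydroxybut-3-en-1-yl)-4-[(3S)-3-methyl-3-(triethylsilyloxy)pent-4-en-1-yl]oxan-2-one (C11 carbinol as epimer mixture)
Conditions: allyl bromide, Zn, THF/sat. aq. NH4Cl, 0 °C
Reagents that add atoms: allyl bromide, C=CCBr
Why: Barbier allylation with allylzinc in aqueous medium is selective for the aldehyde over the lactone and avoids the base that would eliminate the β-acyloxy group; the C11 epimers are erased in step 10.

Step 8
Reactants: 10 homoallylic alcohol lactone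
Product: 11 (4R,5S)-5-(1-hydroxybut-3-en-1-yl)-4-[(3S)-3-hydroxy-3-methylpent-4-en-1-yl]oxan-2-one
Conditions: HF·pyridine, pyridine, THF, 0 °C to rt
Reagents that add atoms: none
Why: Fluoride-mediated desilylation frees the tertiary allylic hydroxyl, which should speed up metathesis at the hindered vinyl group and is needed later as the directing group.

Step 9
Reactants: 11 diol diene lactone
Product: 12 trans-fused bicyclic diol lactone (cyclonona[c]pyran-3-one core, Z-C8=C9, 7S tertiary alcohol, C11 carbinol epimers)
Conditions: second-generation Hoveyda–Grubbs catalyst (10 mol%), toluene (1 mM), 80 °C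
Reagents that add atoms: none
Why: Ring-closing metathesis should close the nine-membered ring because the trans-diequatorial arms on the δ-lactone hold the only two alkenes of the molecule together, and the ring size enforces the Z-alkene.

Step 10
Reactants: 12 bicyclic diol lactone
Product: 13 bicyclic 11-ketone (7-hydroxy-7-methyl-Z-8-ene δ-lactone)
Conditions: Dess–Martin periodinane, CH2Cl2, 0 °C to rt
Reagents that add atoms: none
Why: Dess–Martin oxidation converts both C11 epimers into one ketone under non-basic conditions, while the tertiary C7 alcohol cannot be oxidised.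

Step 11
Reactants: 13 bicyclic 11-ketone
Product: 14 bicyclic 11-methylene lactone with free 7-hydroxyl
Conditions: CH2Br2, Zn, TiCl4, THF/CH2Cl2, 0 °C to rt
Reagents that add atoms: dibromomethane, BrCBr
Why: Takai–Lombardo methylenation with the non-basic zinc–titanium methylene reagent should install the exocyclic methylene without epimerising C11a, without β-elimination of the C1 acyloxy group and without attack on the lactone, reacting through the open keto form even if part of 13 rests as a transannular hemiketal.

Step 12
Reactants: 14 bicyclic 11-methylene lactone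
Product: 15 (8R,9R)-8,9-epoxy-7-hydroxy lactone (cis epoxy alcohol)
Conditions: VO(acac)2 (5 mol%), t-BuOOH, CH2Cl2, 0 °C
Reagents that add atoms: tert-butyl hydroperoxide, CC(C)(C)OO
Why: Vanadium-catalysed hydroxyl-directed epoxidation delivers oxygen from the vanadate ester of the C7 alcohol to the adjacent Z-alkene on the hydroxyl-bearing face, which for medium-ring allylic alcohols gives the cis epoxy alcohol, and leaves the undirected exocyclic methylene alone.

Step 13
Reactants: 15 epoxy alcohol lactone
Product: 16 7-O-triethylsilyl epoxy lactone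
Conditions: Et3SiOTf, 2,6-lutidine, CH2Cl2, −78 °C
Reagents that add atoms: triethylsilyl trifluoromethanesulfonate, CC[Si](CC)(CC)OS(=O)(=O)C(F)(F)F
Why: Low-temperature silylation masks the tertiary alcohol so that neither the enolate chemistry of step 14 nor the basic stages of step 20 can start a Payne rearrangement of the neighbouring epoxide.

Step 14
Reactants: 16 7-O-triethylsilyl epoxy lactone
Product: 18 4-(diphenoxyphosphoryl) lactone (C4 epimers), via lactone phosphonite 17 (not isolated)
Conditions: LiN(iPr)2, THF, −78 °C; ClP(OPh)2, −78 to 0 °C; then t-BuOOH, 0 °C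
Reagents that add atoms: diphenyl phosphorochloridite, ClP(Oc1ccccc1)Oc1ccccc1; tert-butyl hydroperoxide, CC(C)(C)OO
Why: C-Phosphinylation of the lactone lithium enolate with a trivalent phosphorus chloride followed by oxidation of the phosphonite (a known route to α-phosphono lactones) places the diaryl phosphonate on C4; the new C4 centre is lost in step 20.

Step 15
Reactants: 19 2-methylbut-3-yn-2-ol
Product: 20 triethyl[(2-methylbut-3-yn-2-yl)oxy]silane
Conditions: Et3SiCl, imidazole, DMAP (cat.), DMF, rt
Reagents that add atoms: chlorotriethylsilane, CC[Si](Cl)(CC)CC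
Why: Silylation protects the future C15 hydroxyl so that it cannot start a Payne rearrangement of the side-chain epoxide under the basic conditions of step 20.

Step 16
Reactants: 20 triethyl[(2-methylbut-3-yn-2-yl)oxy]silane
Product: 21 4-methyl-4-(triethylsilyloxy)pent-2-yn-1-ol
Conditions: n-BuLi, (CH2O)n, THF, −78 °C to rt
Reagents that add atoms: formaldehyde (as paraformaldehyde), C=O
Why: Hydroxymethylation of the lithium acetylide with formaldehyde gives the propargylic alcohol.

Step 17
Reactants: 21 4-methyl-4-(triethylsilyloxy)pent-2-yn-1-ol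
Product: 22 (2E)-4-methyl-4-(triethylsilyloxy)pent-2-en-1-ol
Conditions: NaAlH2(OCH2CH2OMe)2, THF, 0 °C; aq. potassium sodium tartrate
Reagents that add atoms: none
Why: Hydroxyl-directed trans-hydroalumination of the propargylic alcohol gives the E-allylic alcohol only.

Step 18
Reactants: 22 (2E)-4-methyl-4-(triethylsilyloxy)pent-2-en-1-ol
Product: 23 [(2S,3R)-3-[2-(triethylsilyloxy)propan-2-yl]oxiran-2-yl]methanol
Conditions: Ti(OiPr)4 (10 mol%), L-(+)-diethyl tartrate (12 mol%), t-BuOOH, 4 Å MS, CH2Cl2, −20 °C
Reagents that add atoms: tert-butyl hydroperoxide, CC(C)(C)OO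
Why: Sharpless asymmetric epoxidation with the L-(+)-tartrate delivers oxygen to one face of the E-allylic alcohol and sets both oxirane carbons, which become C13 and C14.

Step 19
Reactants: 23 epoxy alcohol
Product: 24 (2R,3R)-3-[2-(triethylsilyloxy)propan-2-yl]oxirane-2-carbaldehyde
Conditions: Dess–Martin periodinane, NaHCO3, CH2Cl2, 0 °C
Reagents that add atoms: none
Why: Buffered Dess–Martin oxidation gives the epoxy aldehyde without epimerisation, since the oxirane carbon next to the carbonyl does not enolise readily.

Step 20
Reactants: 18 4-(diphenoxyphosphoryl) lactone and 24 (2R,3R)-3-[2-(triethylsilyloxy)propan-2-yl]oxirane-2-carbaldehyde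
Product: 27 7,15-bis-O-triethylsilyl ether of the target, via Z-alkylidene lactone 25 (not isolated), via lithium carboxylate 26 (not isolated)
Conditions: NaN(SiMe3)2 (1.05 equiv), THF, −78 °C; 24 (1.3 equiv), −78 to −20 °C; then LiOH (3 equiv), THF/H2O, 0 °C to rt; then 1 M HCl to pH 3, 0 °C
Reagents that add atoms: lithium hydroxide, [Li+].[OH-]
Why: The sodium phosphonate of 18 adds to aldehyde 24 and collapses by syn-elimination of diphenyl phosphate (Horner–Wadsworth–Emmons olefination, Z-selective diaryl phosphonate variant) to Z-alkylidene lactone 25; hydroxide then opens the δ-lactone to carboxylate 26 and frees the C1 hydroxyl, and the C3 carboxylate attacks the neighbouring allylic epoxide carbon C13 to give the butenolide and the C14 hydroxyl, so the six-membered lactone is exchanged for the five-membered one. The closest known reaction types are the Z-selective olefination of aldehydes with α-substituted diaryl phosphonoacetates and α-phosphono lactones, and the lactonisation of (Z)-γ,δ-epoxy-α,β-unsaturated acids to 5-(1-hydroxyalkyl)butenolides. The butenolide closes in the 5-exo-tet mode by SN2 attack of oxygen on C13, the 6-endo attack on C14 being disfavoured by ring size and by the lack of allylic activation. C13 is set by inversion of the (S)-configured oxirane carbon from the Sharpless epoxidation, C14 keeps its oxygen with retention, and the alkene geometry is fixed by the ring once closed. The step needs Z selectivity, which the aryloxy groups on phosphorus (fast, irreversible elimination from the kinetic adduct) and the branched substituent C4a on the carbanion should secure, and it needs both epoxides to stay in place under base, which the silyl ethers on O7 and O15 secure by blocking Payne migration; any E isomer cannot lactonise and returns as the δ-lactone. The final acidification closes any ring-opened hydroxy acid to the butenolide, γ-lactone formation from the Z-acid being faster than δ-lactone formation through O1 or O14.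

Step 21
Reactants: 27 7,15-bis-O-triethylsilyl ether of the target
Product: 28 CNP0411123.2 (target)
Conditions: HF·pyridine, pyridine, THF, 0 °C to rt
Reagents that add atoms: none
Why: Buffered fluoride desilylation should remove both tertiary triethylsilyl ethers without opening the oxirane or epimerising the butenolide γ-carbon, which a basic fluoride source might do.

**Compound list**
1 | (S)-(+)-linalool, (3S)-3,7-dimethylocta-1,6-dien-3-ol | CC(C)=CCC[C@](C)(O)C=C | starting material
2 | (3S)-3,7-dimethyl-3-(triethylsilyloxy)octa-1,6-diene | CC(C)=CCC[C@](C)(O[Si](CC)(CC)CC)C=C | intermediate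
3 | (4S)-4-methyl-4-(triethylsilyloxy)hex-5-enal | O=CCC[C@](C)(O[Si](CC)(CC)CC)C=C | intermediate
4 | (2E,6S)-6-methyl-6-(triethylsilyloxy)octa-2,7-dienal | O=C/C=C/CC[C@](C)(O[Si](CC)(CC)CC)C=C | intermediate
5 | S-tert-butyl thioacetate | CC(=O)SC(C)(C)C | starting material
6 | 1-(tert-butylsulfanyl)-1-(trimethylsilyloxy)ethene | C=C(O[Si](C)(C)C)SC(C)(C)C | intermediate
7 | S-tert-butyl (3S,6S)-6-methyl-3-(2-oxoethyl)-6-(triethylsilyloxy)oct-7-enethioate | O=CC[C@@H](CC(=O)SC(C)(C)C)CC[C@](C)(O[Si](CC)(CC)CC)C=C | intermediate
8 | S-tert-butyl (3R,6S)-3-[(2S)-1-hydroxy-3-oxopropan-2-yl]-6-methyl-6-(triethylsilyloxy)oct-7-enethioate | O=C[C@H](CO)[C@@H](CC(=O)SC(C)(C)C)CC[C@](C)(O[Si](CC)(CC)CC)C=C | intermediate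
9 | (3S,4R)-4-[(3S)-3-methyl-3-(triethylsilyloxy)pent-4-en-1-yl]-6-oxooxane-3-carbaldehyde (trans) | O=C[C@@H]1COC(=O)C[C@H]1CC[C@](C)(O[Si](CC)(CC)CC)C=C | intermediate
10 | (4R,5S)-5-(1-hydroxybut-3-en-1-yl)-4-[(3S)-3-methyl-3-(triethylsilyloxy)pent-4-en-1-yl]oxan-2-one (carbinol epimers) | C=CCC(O)[C@@H]1COC(=O)C[C@H]1CC[C@](C)(O[Si](CC)(CC)CC)C=C | intermediate
11 | (4R,5S)-5-(1-hydroxybut-3-en-1-yl)-4-[(3S)-3-hydroxy-3-methylpent-4-en-1-yl]oxan-2-one (carbinol epimers) | C=CCC(O)[C@@H]1COC(=O)C[C@H]1CC[C@](C)(O)C=C | intermediate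
12 | trans-fused bicyclic diol lactone: 7,11-dihydroxy-7-methyl-Z-8-ene cyclonona[c]pyran-3-one (7S, C11 epimers) | OC1C/C=C\[C@@](C)(O)CC[C@@H]2CC(=O)OC[C@@H]12 | intermediate
13 | bicyclic 11-ketone: 7-hydroxy-7-methyl-Z-8-ene cyclonona[c]pyran-3,11-dione (trans-fused, 7S) | O=C1C/C=C\[C@@](C)(O)CC[C@@H]2CC(=O)OC[C@@H]12 | intermediate
14 | bicyclic 11-methylene lactone: 7-hydroxy-7-methyl-11-methylidene-Z-8-ene cyclonona[c]pyran-3-one (trans-fused, 7S) | C=C1C/C=C\[C@@](C)(O)CC[C@@H]2CC(=O)OC[C@@H]12 | intermediate
15 | (7S,8R,9R)-8,9-epoxy-7-hydroxy-7-methyl-11-methylidene cyclonona[c]pyran-3-one (trans-fused, cis epoxy alcohol) | C=C1C[C@H]2O[C@H]2[C@@](C)(O)CC[C@@H]3CC(=O)OC[C@@H]13 | intermediate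
16 | 7-O-triethylsilyl ether of 15 | C=C1C[C@H]2O[C@H]2[C@@](C)(O[Si](CC)(CC)CC)CC[C@@H]3CC(=O)OC[C@@H]13 | intermediate
17 | 4-(diphenoxyphosphanyl) lactone (phosphonite, C4 epimers) | C=C1C[C@H]2O[C@H]2[C@@](C)(O[Si](CC)(CC)CC)CC[C@@H]3C(P(Oc4ccccc4)Oc4ccccc4)C(=O)OC[C@@H]13 | intermediate
18 | 4-(diphenoxyphosphoryl) lactone (phosphonate, C4 epimers) | C=C1C[C@H]2O[C@H]2[C@@](C)(O[Si](CC)(CC)CC)CC[C@@H]3C(P(=O)(Oc4ccccc4)Oc4ccccc4)C(=O)OC[C@@H]13 | intermediate
19 | 2-methylbut-3-yn-2-ol | C#CC(C)(C)O | starting material
20 | triethyl[(2-methylbut-3-yn-2-yl)oxy]silane | C#CC(C)(C)O[Si](CC)(CC)CC | intermediate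
21 | 4-methyl-4-(triethylsilyloxy)pent-2-yn-1-ol | OCC#CC(C)(C)O[Si](CC)(CC)CC | intermediate
22 | (2E)-4-methyl-4-(triethylsilyloxy)pent-2-en-1-ol | OC/C=C/C(C)(C)O[Si](CC)(CC)CC | intermediate
23 | [(2S,3R)-3-[2-(triethylsilyloxy)propan-2-yl]oxiran-2-yl]methanol | OC[C@@H]1O[C@H]1C(C)(C)O[Si](CC)(CC)CC | intermediate
24 | (2R,3R)-3-[2-(triethylsilyloxy)propan-2-yl]oxirane-2-carbaldehyde | O=C[C@@H]1O[C@H]1C(C)(C)O[Si](CC)(CC)CC | intermediate
25 | Z-alkylidene δ-lactone carrying the side-chain trans epoxide | C=C1C[C@H]2O[C@H]2[C@@](C)(O[Si](CC)(CC)CC)CC[C@@H]3/C(=C/[C@@H]4O[C@H]4C(C)(C)O[Si](CC)(CC)CC)C(=O)OC[C@@H]13 | intermediate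
26 | lithium (Z)-epoxy enoate with free C1 hydroxymethyl | C=C1C[C@H]2O[C@H]2[C@@](C)(O[Si](CC)(CC)CC)CC[C@H](/C(=C/[C@@H]3O[C@H]3C(C)(C)O[Si](CC)(CC)CC)C(=O)[O-])[C@H]1CO.[Li+] | intermediate
27 | 7,15-bis-O-triethylsilyl ether of the target | C=C1C[C@H]2O[C@H]2[C@@](C)(O[Si](CC)(CC)CC)CC[C@H](C3=C[C@H]([C@@H](O)C(C)(C)O[Si](CC)(CC)CC)OC3=O)[C@H]1CO | intermediate
28 | CNP0411123.2 | C=C1C[C@H]2O[C@H]2[C@@](C)(O)CC[C@H](C2=C[C@H]([C@@H](O)C(C)(C)O)OC2=O)[C@H]1CO | target

**Step count and risks**
Total step count: 21. Longest linear sequence: 15 steps (steps 1–3, 5–14, 20, 21).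

Step 20 (key step). The olefination of the ring-constrained phosphono lactone may lose Z selectivity, and the aqueous hydroxide stage may allow epoxide migration after partial silyl loss or conjugate addition of the freed C1 oxygen. The fallback separates the events on an open-chain ester, where the Z selectivity of α-substituted diaryl phosphonoacetates is established. It sets out from 16: methanolysis (K2CO3, MeOH, 0 °C) gives the open-chain hydroxy methyl ester F1, which is silylated at once (t-BuMe2SiCl, imidazole) to the C1 silyl ether F2. Phosphinylation and oxidation as in step 14 give the open-chain diphenyl phosphonoacetate F3, and olefination with 24 (NaH, THF, −78 °C) gives the isolable Z-epoxy enoate F4, which can be purified from any E isomer. Saponification (LiOH, THF/H2O) and acidification to pH 3 close the silylated butenolide F5, and HF·pyridine removes the three silyl groups, returning to the route at 28.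

Step 9. Oligomerisation may outrun closure of the strained nine-membered ring, or the catalyst may stall at the hindered vinyl group. The fallback replaces metathesis by reductive carbonyl coupling and sets out from 10: ozonolysis of both terminal alkenes (O3, pyridine, CH2Cl2, −78 °C) gives the dialdehyde F6. Intramolecular McMurry coupling with low-valent titanium (TiCl3, Zn–Cu, DME, slow addition) then forms C8=C9 to give the cyclononene silyl ether F7, the Z-isomer being the less strained product. HF·pyridine returns to the route at 12.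

Step 6. β-Elimination of the oxygen at C1 (to the α-methylene aldehyde) and epimerisation at C11a may occur while the aldehyde is still present, above all once the lactone has made that oxygen an acyloxy leaving group. The fallback consumes the aldehyde before the lactone is closed and sets out from 7: the crude hydroxymethylation mixture is treated directly with Zn and allyl bromide to give the diol thioester F8. AgOCOCF3 then closes the δ-lactone through the faster-reacting primary hydroxyl, returning to the route at 10.

**Further compounds**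
F1 | step 20 | open-chain hydroxy methyl ester from methanolysis of 16 | C=C1C[C@H]2O[C@H]2[C@@](C)(O[Si](CC)(CC)CC)CC[C@H](CC(=O)OC)[C@H]1CO
F2 | step 20 | C1 tert-butyldimethylsilyl ether of F1 | C=C1C[C@H]2O[C@H]2[C@@](C)(O[Si](CC)(CC)CC)CC[C@H](CC(=O)OC)[C@H]1CO[Si](C)(C)C(C)(C)C
F3 | step 20 | open-chain methyl 2-(diphenoxyphosphoryl)acetate derivative (C4 epimers) | C=C1C[C@H]2O[C@H]2[C@@](C)(O[Si](CC)(CC)CC)CC[C@H](C(C(=O)OC)P(=O)(Oc3ccccc3)Oc3ccccc3)[C@H]1CO[Si](C)(C)C(C)(C)C
F4 | step 20 | methyl (Z)-epoxy enoate | C=C1C[C@H]2O[C@H]2[C@@](C)(O[Si](CC)(CC)CC)CC[C@H](/C(=C/[C@@H]3O[C@H]3C(C)(C)O[Si](CC)(CC)CC)C(=O)OC)[C@H]1CO[Si](C)(C)C(C)(C)C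
F5 | step 20 | butenolide with C1 tert-butyldimethylsilyl ether and two triethylsilyl ethers | C=C1C[C@H]2O[C@H]2[C@@](C)(O[Si](CC)(CC)CC)CC[C@H](C3=C[C@H]([C@@H](O)C(C)(C)O[Si](CC)(CC)CC)OC3=O)[C@H]1CO[Si](C)(C)C(C)(C)C
F6 | step 9 | dialdehyde from double ozonolysis of 10 | O=CCC(O)[C@@H]1COC(=O)C[C@H]1CC[C@](C)(O[Si](CC)(CC)CC)C=O
F7 | step 9 | 7-O-triethylsilyl ether of 12 | OC1C/C=C\[C@@](C)(O[Si](CC)(CC)CC)CC[C@@H]2CC(=O)OC[C@@H]12
F8 | step 6 | diol thioester from in-flask allylation of 8 | C=CCC(O)[C@H](CO)[C@@H](CC(=O)SC(C)(C)C)CC[C@](C)(O[Si](CC)(CC)CC)C=C
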